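The runs stem from a simulated flask from invented constants; noise was put on by code.

If the next flask was to be charged at 0.50 M with the loading held, I first had to know how much target it would give beside isomer of the product A, and whether that charge was worth making.

| flask | substrate | catalyst | remark | time |
|---|---|---|---|---|
| violet | 0.25 M | 0.2 mol% | run made earlier |  |
| grey | 1 M | 0.2 mol% | run made earlier |  |
| flask | 0.50 M | 0.2 mol% |  | 6.0 h |

- violet (time / h: isomer of the product A / %, target / %, substrate / %): 0.667: 52.5, 7.5, 6.3; 2.00: 50.0, 11.8, 6.0; 3.00: 46.9, 14.7, 4.3; 5.00: 43.9, 16.8, 4.6; 8.00: 42.1, 18.2, 5.1
- grey (time / h: isomer of the product A / %, target / %, substrate / %): 0.667: 55.5, 6.4, 6.1; 2.00: 46.0, 13.7, 5.2; 3.00: 42.0, 18.2, 4.4; 5.00: 36.9, 22.7, 4.3; 8.00: 32.4, 24.4, 3.1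

(readings scatter by 0.5 percentage points)

- in percentages every species weighs as the substrate in it: one idle adduct counts as two
- for target the idle adduct is counted in
- the numbers in the tables scatter with a standard deviation of 0.5 percentage points
- what may be going on: substrate <-> target; target <-> isomer of the product A; isomer of the product A + catalyst <-> isomer of the product B + catalyst; isomer of the product B <-> substrate; substrate + target <-> idle adduct; target <-> isomer of the product C
- in an amount of target, one idle adduct counts as one target

1. share of isomer of the product A in isomer of the product A plus target at 20 s
2. share of isomer of the product A in isomer of the product A plus target at 10 min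
3. share of isomer of the product A in isomer of the product A plus target at 6.0 h

Counted in fractions of the charge, a step of one molecule runs alike at every charge. Two steps on the list of possible ones do not: substrate and target joining to idle adduct, and the catalysed step, whose catalyst concentration grows with the charge at a held loading. So I followed the charge concentration and read it in doublings, the flask standing at twice violet's charge and half grey's.

I took the share of isomer of the product A in it plus target, a selectivity. Interpolated to 6.0 h between the readings at 5.00 h and 8.00 h, it came to 71.5% in violet and 60.3% in grey. Across the 2.00 doublings between them, that gave 5.6 percentage points for the doubling loss, the share read as given up per doubling of the charge between these two runs, at held loading and at 6.0 h. The flask stands one doubling of charge above violet, which put its share at 65.9%, and on that figure I kept the charge at 0.50 M. The readings begin at 0.667 h, later than the two earlier asked times, so I reckoned nothing there.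

The forecast gave 45%, 91% and 66% (range 62.5% to 69.5%), and its grounds for the first ran: “the share is very uncertain”.

The flask gave 69.6% at 20 s, 93.0% at 10 min and 66.3% at 6.0 h. At that last time it held 22.1% as idle adduct, each one weighing as two. From violet's interpolated 71.5% to the flask's share is a fall of 5.2 points over one doubling, beside my doubling loss of 5.6 points.

    substrate ⇌ target (K = 2.50, k = 0.0220 /min)
    target ⇌ isomer of the product A (K = 3.62, k = 0.00133 /min)
    isomer of the product A + catalyst ⇌ isomer of the product B + catalyst, rate k3*[catalyst]*[isomer of the product A] forward; the back reaction follows from the equilibrium constant (K = 0.480, k = 50.9 /M/min)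
    isomer of the product B ⇌ substrate (k = 0.634 /min)
    substrate + target ⇌ idle adduct, settled at all times (K = 55.8 /M)
    target ⇌ isomer of the product C (K = 0.646, k = 0.0472 /min)

A neighbour flask charged at 0.30 M, loading and time held, stands 0.263 of a doubling above violet, so the doubling loss put its share at 70.0%. The computed neighbour gave 70.1% at 6.0 h.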